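**Plan**

- Numbering of ring A: C1 (prenyl), C2 (OH), C3 (H), C4 (OH), C5 (CHO), C6 (aroyl); C7 is the ketone carbon; ring B is the bromo-orcinol ring.
- Enabling feature: ring A is a hexasubstituted resorcinol. C1–C4 carry the 1,3-dioxygen pattern of a γ-prenylated acetoacetate, and the neighbouring C5 and C6 both carry carbonyl carbons, i.e. an alkyne flanked by two acceptors.
- Retrosynthesis: the two ring B methoxymethyl ethers come off first. Ring A is then cut at C1–C6 and C4–C5 into a 1-methoxy-1,3-bis(trimethylsilyloxy)diene and a 4-aryl-4-oxobut-2-ynal. The ynal is cut at the C7–alkyne bond (ring B benzaldehyde plus propargyl alcohol), and the diene at the prenyl–γ-carbon bond.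
- Forward: ring B is bought as orcinol and is protected, formylated and brominated. The four-carbon chain is attached and oxidised to the keto ynal. Ring A is made last, in one step, by [4+2] cycloaddition and aromatisation.
- Stereochemistry: the target has no stereocentre and no stereodefined double bond. The racemic carbinol and the sp3 centres of the cycloadduct are erased by oxidation and aromatisation.

Key step: step 9

Remark: the silyl enol ether and the bis(silyloxy)diene are drawn as single (Z) isomers. Mixtures of double-bond isomers are expected and do not matter, because these double bonds end up in the aromatic ring.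

**Route**

Step 1
Reactants: 1 methyl acetoacetate; 2 1-bromo-3-methylbut-2-ene
Product: 4 methyl 7-methyl-3-oxooct-6-enoate, via sodium lithium dianion 3 (not isolated)
Conditions: NaH, THF, 0 °C; n-BuLi, 0 °C; then 2, 0 °C → rt; 1 M HCl quench
Reagents that add atoms: none
Why: γ-Alkylation of a β-keto ester dianion, in which the second deprotonation creates the more reactive terminal carbanion that displaces the allylic bromide (SN2) while the α-position stays blocked as the enolate.

Step 2
Reactants: 4 methyl 7-methyl-3-oxooct-6-enoate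
Product: 5 methyl (2Z)-7-methyl-3-(trimethylsilyloxy)octa-2,6-dienoate
Conditions: Me3SiCl, Et3N, hexane, rt
Reagents that add atoms: chlorotrimethylsilane, C[Si](C)(C)Cl
Why: O-Silylation of the enolised β-keto ester under soft enolisation is the standard first stage of bis(silyl enol ether) formation.

Step 3
Reactants: 5 methyl (2Z)-7-methyl-3-(trimethylsilyloxy)octa-2,6-dienoate
Product: 7 (1Z,3Z)-1-methoxy-7-methyl-1,3-bis(trimethylsilyloxy)octa-1,3,6-triene, via lithium dienolate 6 (not isolated)
Conditions: LiN(i-Pr)2, THF, −78 °C; then Me3SiCl, −78 °C → rt; non-aqueous work-up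
Reagents that add atoms: chlorotrimethylsilane, C[Si](C)(C)Cl
Why: Kinetic γ-deprotonation of the β-silyloxy enoate and O-silylation of the resulting dienolate is the established route to 1-alkoxy-1,3-bis(silyloxy)dienes, with the remote trisubstituted alkene as a spectator.

Step 4
Reactants: 8 orcinol
Product: 9 1,3-bis(methoxymethoxy)-5-methylbenzene
Conditions: NaH, MOMCl, DMF, 0 °C → rt
Reagents that add atoms: chloromethyl methyl ether, COCCl
Why: Williamson-type O-alkylation of the bis(phenoxide) installs ethers that direct the next metalation and later keep the phenols from adding to the ynone.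

Step 5
Reactants: 9 1,3-bis(methoxymethoxy)-5-methylbenzene
Product: 11 2,6-bis(methoxymethoxy)-4-methylbenzaldehyde, via aryllithium 10 (not isolated)
Conditions: n-BuLi, TMEDA, THF, 0 °C; then DMF, 0 °C → rt; H2O quench
Reagents that add atoms: N,N-dimethylformamide, CN(C)C=O
Why: Directed ortho-metalation takes place at the position flanked by both methoxymethoxy groups, and the aryllithium is formylated by DMF.

Step 6
Reactants: 11 2,6-bis(methoxymethoxy)-4-methylbenzaldehyde
Product: 12 3-bromo-2,6-bis(methoxymethoxy)-4-methylbenzaldehyde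
Conditions: NBS (1.0 equiv), MeCN, 0 °C → rt, dark
Reagents that add atoms: N-bromosuccinimide, O=C1CCC(=O)N1Br
Why: Electrophilic aromatic bromination can only occur at the two equivalent free positions (ortho and para to an ether oxygen, meta to the formyl group), so one equivalent of NBS under ionic conditions should give the single monobromide and leave the benzylic methyl group alone.

Step 7
Reactants: 12 3-bromo-2,6-bis(methoxymethoxy)-4-methylbenzaldehyde; 13 prop-2-yn-1-ol
Product: 15 1-[3-bromo-2,6-bis(methoxymethoxy)-4-methylphenyl]but-2-yne-1,4-diol (racemic), via dilithio alkynolate 14 (not isolated)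
Conditions: 13 (2.2 equiv), n-BuLi (4.3 equiv), THF, −78 → 0 °C; then 12, −78 → 0 °C; H2O quench
Reagents that add atoms: none
Why: 1,2-Addition of a lithium acetylide to the aldehyde, with all n-BuLi consumed in forming the O,C-dilithio reagent before 12 is added, so bromine–lithium exchange should not compete.

Step 8
Reactants: 15 1-[3-bromo-2,6-bis(methoxymethoxy)-4-methylphenyl]but-2-yne-1,4-diol
Product: 17 4-[3-bromo-2,6-bis(methoxymethoxy)-4-methylphenyl]-4-oxobut-2-ynal, via hydroxy ynal 16 (not isolated)
Conditions: Dess–Martin periodinane (3 equiv), CH2Cl2, 0 °C → rt; filtration through a short silica pad, used at once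
Reagents that add atoms: none
Why: Dess–Martin oxidation converts both the primary propargylic alcohol and the benzylic-propargylic carbinol to carbonyl groups under non-aqueous, amine-free conditions that neither hydrate the ynal nor add a nucleophile to it.

Step 9
Reactants: 7 (1Z,3Z)-1-methoxy-7-methyl-1,3-bis(trimethylsilyloxy)octa-1,3,6-triene; 17 4-[3-bromo-2,6-bis(methoxymethoxy)-4-methylphenyl]-4-oxobut-2-ynal
Product: 20 2-[3-bromo-2,6-bis(methoxymethoxy)-4-methylbenzoyl]-4,6-dihydroxy-3-(3-methylbut-2-en-1-yl)benzaldehyde, via cycloadduct 18 (not isolated), via aryl silyl ether 19 (not isolated)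
Conditions: 7 (1.5 equiv), toluene, −40 °C → rt, argon; then 0.5 M aq HCl, THF, 0 °C
Reagents that add atoms: none
Why: Diene 7 (three oxygen donors) and the alkyne of 17 (two carbonyl acceptors) should undergo a normal-demand, strongly asynchronous Diels–Alder reaction in which the prenyl-bearing γ-carbon of the diene leads by bonding to C6 and the ketene acetal carbon then bonds to C5; cycloadduct 18 should lose methoxytrimethylsilane from its mixed ketal and tautomerise to aryl silyl ether 19, which the dilute acid work-up cleaves to 20. The closest known reaction type is the Diels–Alder benzannulation of 1-alkoxy-1,3-bis(silyloxy)dienes with acetylenic esters, ketones and aldehydes, which gives resorcinols directly. Ring A closes in the cycloaddition itself, both new bonds (C1–C6 and C4–C5) being made between the two components; in the stepwise limit this is a Mukaiyama–Michael addition followed by 6-exo-trig attack of the allenolate carbon C5 on the silyloxycarbenium carbon C4. No stereocentre survives, because the two sp3 ring carbons of 18 become aromatic. The step needs regioselectivity, which should come from the formyl group being the stronger and smaller acceptor (it directs the nucleophilic terminus to its β-carbon C6) and from the fully substituted ketene acetal terminus preferring to bond beside the formyl group and not beside the 2,6-disubstituted aroyl group. It also needs chemoselectivity for the alkyne over the two carbonyl groups, which the absence of any Lewis acid and the hindrance of the ketone should provide.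

Step 10
Reactants: 20 2-[3-bromo-2,6-bis(methoxymethoxy)-4-methylbenzoyl]-4,6-dihydroxy-3-(3-methylbut-2-en-1-yl)benzaldehyde
Product: 21 Pestalone C
Conditions: 3 M aq HCl, THF, rt
Reagents that add atoms: none
Why: Acid-catalysed acetal hydrolysis removes the two aryl methoxymethyl ethers, which are activated by the ortho ketone, at a temperature low enough that the prenyl group should not cyclise onto the C2 hydroxyl.

**Compound list**

1 | methyl acetoacetate | COC(=O)CC(C)=O | starting material
2 | 1-bromo-3-methylbut-2-ene | CC(C)=CCBr | starting material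
3 | sodium lithium dianion of methyl acetoacetate (formed in the flask) | COC([O-])=CC([O-])=C.[Na+].[Li+] | intermediate
4 | methyl 7-methyl-3-oxooct-6-enoate | COC(=O)CC(=O)CCC=C(C)C | intermediate
5 | methyl (2Z)-7-methyl-3-(trimethylsilyloxy)octa-2,6-dienoate | COC(=O)/C=C(\O[Si](C)(C)C)CCC=C(C)C | intermediate
6 | lithium dienolate of 5 (formed in the flask) | [Li+].COC([O-])=CC(O[Si](C)(C)C)=CCC=C(C)C | intermediate
7 | (1Z,3Z)-1-methoxy-7-methyl-1,3-bis(trimethylsilyloxy)octa-1,3,6-triene | CO/C(O[Si](C)(C)C)=C/C(O[Si](C)(C)C)=C/CC=C(C)C | intermediate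
8 | orcinol (5-methylbenzene-1,3-diol) | Cc1cc(O)cc(O)c1 | starting material
9 | 1,3-bis(methoxymethoxy)-5-methylbenzene | COCOc1cc(C)cc(OCOC)c1 | intermediate
10 | [2,6-bis(methoxymethoxy)-4-methylphenyl]lithium (formed in the flask) | [Li]c1c(OCOC)cc(C)cc1OCOC | intermediate
11 | 2,6-bis(methoxymethoxy)-4-methylbenzaldehyde | COCOc1cc(C)cc(OCOC)c1C=O | intermediate
12 | 3-bromo-2,6-bis(methoxymethoxy)-4-methylbenzaldehyde | COCOc1cc(C)c(Br)c(OCOC)c1C=O | intermediate
13 | prop-2-yn-1-ol | C#CCO | starting material
14 | lithium 3-lithioprop-2-yn-1-olate (formed in the flask) | [Li]C#CCO[Li] | intermediate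
15 | 1-[3-bromo-2,6-bis(methoxymethoxy)-4-methylphenyl]but-2-yne-1,4-diol (racemic) | OCC#CC(O)c1c(OCOC)cc(C)c(Br)c1OCOC | intermediate
16 | 4-[3-bromo-2,6-bis(methoxymethoxy)-4-methylphenyl]-4-hydroxybut-2-ynal (racemic, formed in the flask) | O=CC#CC(O)c1c(OCOC)cc(C)c(Br)c1OCOC | intermediate
17 | 4-[3-bromo-2,6-bis(methoxymethoxy)-4-methylphenyl]-4-oxobut-2-ynal | O=CC#CC(=O)c1c(OCOC)cc(C)c(Br)c1OCOC | intermediate
18 | cycloadduct: 2-[3-bromo-2,6-bis(methoxymethoxy)-4-methylbenzoyl]-6-methoxy-3-(3-methylbut-2-en-1-yl)-4,6-bis(trimethylsilyloxy)cyclohexa-1,4-diene-1-carbaldehyde (mixture of diastereomers, formed in the flask) | COC1(O[Si](C)(C)C)C=C(O[Si](C)(C)C)C(CC=C(C)C)C(C(=O)c2c(OCOC)cc(C)c(Br)c2OCOC)=C1C=O | intermediate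
19 | 2-[3-bromo-2,6-bis(methoxymethoxy)-4-methylbenzoyl]-6-hydroxy-3-(3-methylbut-2-en-1-yl)-4-(trimethylsilyloxy)benzaldehyde (formed in the flask) | CC(C)=CCc1c(O[Si](C)(C)C)cc(O)c(C=O)c1C(=O)c1c(OCOC)cc(C)c(Br)c1OCOC | intermediate
20 | 2-[3-bromo-2,6-bis(methoxymethoxy)-4-methylbenzoyl]-4,6-dihydroxy-3-(3-methylbut-2-en-1-yl)benzaldehyde (Pestalone C, ring B bis(methoxymethyl) ether) | CC(C)=CCc1c(O)cc(O)c(C=O)c1C(=O)c1c(OCOC)cc(C)c(Br)c1OCOC | intermediate
21 | Pestalone C, 2-(3-bromo-2,6-dihydroxy-4-methylbenzoyl)-4,6-dihydroxy-3-(3-methylbut-2-en-1-yl)benzaldehyde | CC(C)=CCc1c(O)cc(O)c(C=O)c1C(=O)c1c(O)cc(C)c(Br)c1O | target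

**Step count and risks**

Total steps: 10. Longest linear sequence: 7 steps (orcinol 8 to 21, steps 4–10); the diene branch (steps 1–3) joins at step 9.

Steps most likely to fail:

1. Step 9. The process at risk is the first bond forming at C5 (β to the ketone) or at the formyl carbon, which would give the isomeric resorcinol or open-chain adducts. The fallback removes the second acceptor by carrying C7 at the carbinol level. It sets out from 12 and comes back to the route at 21.
   - HC≡CMgBr (THF, 0 °C) should give propargylic alcohol F1.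
   - TBSOTf with 2,6-lutidine should give silyl ether F2.
   - LiN(i-Pr)2 followed by DMF should give silyloxy ynal F3, whose alkyne has the formyl group as its only acceptor.
   - Cycloaddition of F3 with 7 under the conditions of step 9 (warming if needed) should give benzaldehyde F4 with the prenyl-bearing carbon bonded to the carbinol-bearing alkyne carbon.
   - A free C7 carbinol would close onto the C5 aldehyde as a lactol, so the two carbonyl groups are set together. NaH and MOMCl cap the ring A phenols to give tetraether F5. NaBH4 reduces the aldehyde to benzylic alcohol F6. Bu4NF removes the silyl group to give diol F7. A twofold Swern oxidation ((COCl)2, DMSO, Et3N, −78 °C) gives keto aldehyde F8.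
   - F8 enters step 10, where the acid removes all four methoxymethyl groups.

2. Step 8. The process at risk is degradation of the doubly activated ynal, or ionisation of the electron-rich benzylic carbinol by the acetic acid released, while both oxidations are pushed to completion. The fallback sets the ketone first and leaves only one short oxidation for the end. It sets out from 12 and comes back to the route at 17.
   - The lithium acetylide of tert-butyldimethyl(prop-2-yn-1-yloxy)silane (n-BuLi, THF, −78 °C) should add to 12 to give carbinol F9.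
   - MnO2 in CH2Cl2 should oxidise the benzylic-propargylic carbinol to the storable ynone F10.
   - HF·pyridine in THF should free the primary alcohol, giving hydroxy ynone F11.
   - A single brief MnO2 oxidation, filtered and used directly, should give 17.

3. Step 10. The process at risk is acid-promoted cyclisation of the prenyl group onto the neighbouring C2 hydroxyl (chroman formation) while the acetals are hydrolysed. The fallback keeps that hydroxyl silylated during the acid step. It sets out from 4 and comes back to the route at 21.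
   - Double silylation of 4 with TBSOTf and Et3N (Et2O, 0 °C → rt) should give bis(tert-butyldimethylsilyloxy)diene F12.
   - Cycloaddition of F12 with 17 as in step 9, with a neutral work-up, should give silyl ether F13, in which the C2 oxygen stays silylated and the C4 hydroxyl is free.
   - 3 M aq HCl in THF should then remove the ring B methoxymethyl groups without a free phenol next to the prenyl group, giving triol F14.
   - HF·pyridine in THF should cleave the aryl silyl ether to give 21.

**Further compounds**

F1 | step 9 | 1-[3-bromo-2,6-bis(methoxymethoxy)-4-methylphenyl]prop-2-yn-1-ol (racemic) | C#CC(O)c1c(OCOC)cc(C)c(Br)c1OCOC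
F2 | step 9 | {1-[3-bromo-2,6-bis(methoxymethoxy)-4-methylphenyl]prop-2-yn-1-yl}oxy(tert-butyl)dimethylsilane (racemic) | C#CC(O[Si](C)(C)C(C)(C)C)c1c(OCOC)cc(C)c(Br)c1OCOC
F3 | step 9 | 4-[3-bromo-2,6-bis(methoxymethoxy)-4-methylphenyl]-4-(tert-butyldimethylsilyloxy)but-2-ynal (racemic) | O=CC#CC(O[Si](C)(C)C(C)(C)C)c1c(OCOC)cc(C)c(Br)c1OCOC
F4 | step 9 | 2-{[3-bromo-2,6-bis(methoxymethoxy)-4-methylphenyl](tert-butyldimethylsilyloxy)methyl}-4,6-dihydroxy-3-(3-methylbut-2-en-1-yl)benzaldehyde (racemic) | CC(C)=CCc1c(O)cc(O)c(C=O)c1C(O[Si](C)(C)C(C)(C)C)c1c(OCOC)cc(C)c(Br)c1OCOC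
F5 | step 9 | 2-{[3-bromo-2,6-bis(methoxymethoxy)-4-methylphenyl](tert-butyldimethylsilyloxy)methyl}-4,6-bis(methoxymethoxy)-3-(3-methylbut-2-en-1-yl)benzaldehyde (racemic) | CC(C)=CCc1c(OCOC)cc(OCOC)c(C=O)c1C(O[Si](C)(C)C(C)(C)C)c1c(OCOC)cc(C)c(Br)c1OCOC
F6 | step 9 | [2-{[3-bromo-2,6-bis(methoxymethoxy)-4-methylphenyl](tert-butyldimethylsilyloxy)methyl}-4,6-bis(methoxymethoxy)-3-(3-methylbut-2-en-1-yl)phenyl]methanol (racemic) | CC(C)=CCc1c(OCOC)cc(OCOC)c(CO)c1C(O[Si](C)(C)C(C)(C)C)c1c(OCOC)cc(C)c(Br)c1OCOC
F7 | step 9 | [3-bromo-2,6-bis(methoxymethoxy)-4-methylphenyl][2-(hydroxymethyl)-3,5-bis(methoxymethoxy)-6-(3-methylbut-2-en-1-yl)phenyl]methanol (racemic) | CC(C)=CCc1c(OCOC)cc(OCOC)c(CO)c1C(O)c1c(OCOC)cc(C)c(Br)c1OCOC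
F8 | step 9 | 2-[3-bromo-2,6-bis(methoxymethoxy)-4-methylbenzoyl]-4,6-bis(methoxymethoxy)-3-(3-methylbut-2-en-1-yl)benzaldehyde | CC(C)=CCc1c(OCOC)cc(OCOC)c(C=O)c1C(=O)c1c(OCOC)cc(C)c(Br)c1OCOC
F9 | step 8 | 1-[3-bromo-2,6-bis(methoxymethoxy)-4-methylphenyl]-4-(tert-butyldimethylsilyloxy)but-2-yn-1-ol (racemic) | CC(C)(C)[Si](C)(C)OCC#CC(O)c1c(OCOC)cc(C)c(Br)c1OCOC
F10 | step 8 | 1-[3-bromo-2,6-bis(methoxymethoxy)-4-methylphenyl]-4-(tert-butyldimethylsilyloxy)but-2-yn-1-one | CC(C)(C)[Si](C)(C)OCC#CC(=O)c1c(OCOC)cc(C)c(Br)c1OCOC
F11 | step 8 | 1-[3-bromo-2,6-bis(methoxymethoxy)-4-methylphenyl]-4-hydroxybut-2-yn-1-one | OCC#CC(=O)c1c(OCOC)cc(C)c(Br)c1OCOC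
F12 | step 10 | (1Z,3Z)-1-methoxy-7-methyl-1,3-bis(tert-butyldimethylsilyloxy)octa-1,3,6-triene | CO/C(O[Si](C)(C)C(C)(C)C)=C/C(O[Si](C)(C)C(C)(C)C)=C/CC=C(C)C
F13 | step 10 | 2-[3-bromo-2,6-bis(methoxymethoxy)-4-methylbenzoyl]-4-(tert-butyldimethylsilyloxy)-6-hydroxy-3-(3-methylbut-2-en-1-yl)benzaldehyde | CC(C)=CCc1c(O[Si](C)(C)C(C)(C)C)cc(O)c(C=O)c1C(=O)c1c(OCOC)cc(C)c(Br)c1OCOC
F14 | step 10 | 2-(3-bromo-2,6-dihydroxy-4-methylbenzoyl)-4-(tert-butyldimethylsilyloxy)-6-hydroxy-3-(3-methylbut-2-en-1-yl)benzaldehyde | CC(C)=CCc1c(O[Si](C)(C)C(C)(C)C)cc(O)c(C=O)c1C(=O)c1c(O)cc(C)c(Br)c1O
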